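The butenolide (ring C: C13=C14–C15(=O)–O–C16, labdane numbering) is disconnected between the vinylic carbon C14 and the lactone carbon C15. Its precursor is an acyclic α-(methoxymethoxy) ketone in which C13 is the carbonyl carbon, C15 is the O–CH2–O carbon of the acetal and C14 is still missing. Lithiated trimethylsilyldiazomethane supplies C14, creates C13=C14 and, as the alkylidene carbene, inserts into the doubly oxygen-activated C15–H lying 1,5 to it; one operation thus closes ring C as a 2-methoxy-2,5-dihydrofuran, oxidised later to the lactone. The cis-decalin (rings A and B) arises from an enantioselective quinone Diels–Alder reaction.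

Key step: step 9

Remark on numbering: labdane numbering is used (ring A: C1–C5 and C10; ring B: C5–C10; C11, C12 side chain; C17 on C8; C18 and C19 on C4; C20 on C10), β is the face of C20, and the target SMILES is read as the cis-fused decalin (H-5 β, C20 β) with 2α-OH, 6α-OH and 4β-CH2OAc.

Assumption: the (R)-configured oxazaborolidinium catalyst of step 2 is taken to expose the quinone face that leads to 4 (by analogy with its α-C–H-bound ester and quinone complexes); if the antipode forms, the (S)-catalyst is used with no other change.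

Step 1
Reactants: 1 (E)-pent-3-en-2-one
Product: 2 (E)-2-(triisopropylsilyloxy)penta-1,3-diene
Conditions: TIPSOTf, Et3N, CH2Cl2, 0 °C
Reagents that add atoms: triisopropylsilyl triflate, CC(C)[Si](C(C)C)(C(C)C)OS(=O)(=O)C(F)(F)F
Why: Silyl enol ether formation by soft enolisation (O-silylation, then loss of a methyl proton to Et3N) should give the cross-conjugated 2-silyloxydiene, the (E)-geometry of the propenyl unit being carried over from 1.

Step 2
Reactants: 2 (E)-2-(triisopropylsilyloxy)penta-1,3-diene; 3 2,6-dimethyl-1,4-benzoquinone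
Product: 4 cis-fused cycloadduct (ring B ene-dione with C6 and C9 carbonyls and C7=C8; ring A C2=C3 TIPS enol ether; 5β-H; 10β-CH3; 4α-CH3)
Conditions: (R)-3,3-diphenyl-1-(o-tolyl)tetrahydropyrrolo[1,2-c][1,3,2]oxazaborole (20 mol %), HNTf2 (18 mol %), CH2Cl2, −78 °C
Reagents that add atoms: none
Why: Catalytic enantioselective Diels–Alder reaction (endo, suprafacial): the oxazaborolidinium cation should bind the unhindered quinone carbonyl (future C6) syn to an α-C–H, the nucleophilic CH2 terminus of the diene adds to the methyl-bearing β-carbon (future C10), the concerted addition fixes the cis ring fusion, the endo rule places the diene methyl α at C4, and the screened face of the bound quinone sets the absolute configuration of C5 and C10.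

Step 3
Reactants: 4 cis-fused cycloadduct
Product: 5 6α-hydroxy enone (C9 carbonyl and C7=C8 retained)
Conditions: NaBH4, CeCl3·7H2O, MeOH/CH2Cl2, −78 °C
Reagents that add atoms: none
Why: Luche reduction (1,2-selective): the C6 carbonyl next to the ring-fusion CH is far less hindered than the C9 carbonyl flanked by the quaternary C10, and hydride should enter from the convex β-face of the folded cis-bicycle (the α-face is covered by ring A and its 4α-methyl), giving the 6α-alcohol.

Step 4
Reactants: 5 6α-hydroxy enone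
Product: 6 6α-TBS ether of 5
Conditions: TBSOTf, 2,6-lutidine, CH2Cl2, −78 → 0 °C
Reagents that add atoms: tert-butyldimethylsilyl triflate, CC(C)(C)[Si](C)(C)OS(=O)(=O)C(F)(F)F
Why: Silylation of the hindered secondary alcohol with the silyl triflate; enone, enol ether and stereocentres are untouched.

Step 5
Reactants: 6 6α-TBS ether
Product: 8 C9 enol triflate with C8=C9 (C7 now CH2), via lithium enolate 7 (not isolated)
Conditions: LiBH(s-Bu)3, THF, −78 °C; then PhNTf2, −78 → 0 °C
Reagents that add atoms: N-phenylbis(trifluoromethanesulfonimide), FC(F)(F)S(=O)(=O)N(c1ccccc1)S(=O)(=O)C(F)(F)F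
Why: Conjugate reduction of the β-unsubstituted enone by the bulky trialkylborohydride gives regiospecifically the C8=C9 enolate (C10 is quaternary, so no isomeric enolate exists), which is O-triflated; no stereocentre is formed because C8 stays sp2.

Step 6
Reactants: 9 but-3-ene-1,2-diol (racemic)
Product: 10 1-(methoxymethoxy)but-3-en-2-ol (racemic)
Conditions: MOMCl (1.0 equiv), i-Pr2NEt, CH2Cl2, −78 → 0 °C
Reagents that add atoms: chloromethyl methyl ether, COCCl
Why: Chemoselective O-alkylation (methoxymethyl ether formation) at the more accessible primary hydroxyl with one equivalent of reagent at low temperature.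

Step 7
Reactants: 10 1-(methoxymethoxy)but-3-en-2-ol; 8 C9 enol triflate
Product: 12 coupled alcohol carrying CH2CH2CH(OH)CH2OCH2OCH3 on C9 (both C13 epimers), via B-alkyl-9-BBN 11 (not isolated)
Conditions: 10, 9-BBN-H (2.2 equiv), THF, 0 °C → rt; then 8, Pd(dppf)Cl2 (10 mol %), AsPh3, Cs2CO3, DMF/H2O, 50 °C
Reagents that add atoms: none
Why: Anti-Markovnikov hydroboration puts boron on the terminal carbon (future C11; the hydroxyl is carried as its borinate), and the B-alkyl Suzuki–Miyaura coupling with the hindered enol triflate forges C9–C11 with the C8=C9 double bond fixed in place; the carbinol centre is inconsequential (oxidised in step 8).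

Step 8
Reactants: 12 coupled alcohol
Product: 13 α-(methoxymethoxy) ketone (C13 carbonyl)
Conditions: 1,1,1-triacetoxy-1,1-dihydro-1,2-benziodoxol-3(1H)-one (DMP), NaHCO3, CH2Cl2, 0 °C → rt
Reagents that add atoms: none
Why: Periodinane oxidation of the secondary alcohol under buffered, non-acidic conditions that spare both silyl groups and the acetal.

Step 9
Reactants: 13 α-(methoxymethoxy) ketone
Product: 17 2-methoxy-2,5-dihydrofuran (ring C at the lactol-ether level; both C15 epimers), via lithium alkoxide adduct 14 (not isolated), via 1-diazoalkene 15 (not isolated), via alkylidene carbene 16 (not isolated)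
Conditions: Me3SiCHN2, n-BuLi, THF, −78 °C; then 13, −78 → 0 °C
Reagents that add atoms: trimethylsilyldiazomethane, C[Si](C)(C)C=[N+]=[N-]
Why: The lithiated silyldiazomethane adds to the C13 ketone and adduct 14 loses Me3SiOLi (Peterson-type elimination) to give diazoalkene 15, which expels N2 to the alkylidene carbene 16 whose carbon is C14. The singlet carbene inserts into a C–H bond of the O–CH2–O group (C15), which lies 1,5 to C14, so the C14–C15 bond and the five-membered ring C form in one concerted event; the closest known reaction type is the alkylidene-carbene 1,5-C–H insertion of α-alkoxy ketones to 2,5-dihydrofurans. The closure is a 1,5-insertion through a five-membered transition state, not an attack on a π bond. The only new stereocentre, the acetal carbon C15, forms as both epimers, which is of no consequence because step 12 turns it into the lactone carbonyl. The step needs chemoselectivity for this C–H bond over addition to the C8=C9 double bond and over other C–H bonds: the two oxygens on C15 make its hydrogens strongly hydridic, the other 1,5-position (C9) bears no hydrogen, and the tetrasubstituted alkene is shielded by the quaternary C10 and the C8 methyl. No other carbonyl group competes for the reagent because C2 is still masked as the TIPS enol ether.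

Step 10
Reactants: 17 2-methoxy-2,5-dihydrofuran
Product: 18 ring A enone (C2 carbonyl; C3=C4; methyl on C4)
Conditions: Pd(OAc)2 (10 mol %), O2 (1 atm), DMSO, 60 °C
Reagents that add atoms: none
Why: Saegusa–Ito oxidation: palladation of the silyl enol ether at C3 and β-hydride elimination of H-4 should give the C3=C4 enone and erase the provisional C4 stereocentre.

Step 11
Reactants: 18 ring A enone
Product: 20 C2 ketone with 4β-CH2SiMe2(O-i-Pr) and 4α-CH3, via trimethylsilyl enol ether 19 (not isolated)
Conditions: (i-PrO)Me2SiCH2MgCl, CuI (20 mol %), Me3SiCl, THF, −78 → −40 °C; then aq. NH4Cl, MeOH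
Reagents that add atoms: (isopropoxydimethylsilyl)methylmagnesium chloride, CC(C)O[Si](C)(C)C[Mg]Cl
Why: Copper-catalysed conjugate addition of the silylmethyl Grignard reagent (Me3SiCl-accelerated): axial attack on C4 anti to the pseudo-axial C5–C6 bond, from the convex β-face of the cis-fused bicycle, should set the quaternary C4 with the CH2Si group (future C19) β and the methyl α; the silyl group is a masked hydroxyl.

Step 12
Reactants: 20 C2 ketone with 4β-CH2SiMe2(O-i-Pr)
Product: 21 butenolide (C15 now the lactone carbonyl)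
Conditions: pyridinium chlorochromate [C5H5NH][CrO3Cl], 4 Å MS, CH2Cl2, rt
Reagents that add atoms: pyridinium chlorochromate, [O-][Cr](=O)(=O)Cl.c1cc[nH+]cc1
Why: Oxidation of the cyclic allylic acetal to the α,β-unsaturated lactone by hexavalent chromium (ionisation of the methoxy group, chromate ester at C15, collapse to the carbonyl), a reaction type known for 2-alkoxy-dihydropyrans and -furans; ketone, silyl ether, C–Si bond and the isolated alkene should be inert, and the two C15 epimers converge.

Step 13
Reactants: 21 butenolide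
Product: 22 19-hydroxy 2-ketone (4β-CH2OH)
Conditions: H2O2 (30 %), KF, KHCO3, THF/MeOH, rt
Reagents that add atoms: hydrogen peroxide, OO
Why: Tamao–Fleming oxidation converts the C–Si bond of the alkoxysilane into C–OH at C19 under near-neutral bicarbonate/fluoride conditions that the butenolide and the TBS ether should tolerate.

Step 14
Reactants: 22 19-hydroxy 2-ketone
Product: 24 2α,19-diol, via alkoxyborohydride 23 (not isolated)
Conditions: Me4NBH(OAc)3, MeCN/AcOH, −30 °C
Reagents that add atoms: none
Why: Saksena–Evans hydroxyl-directed reduction: the axial 4β-CH2OH exchanges an acetate on boron and delivers hydride intramolecularly to the β-face of the C2 carbonyl, which should give the 2α-alcohol (trans to C19); the reagent does not reduce the lactone.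

Step 15
Reactants: 24 2α,19-diol
Product: 25 19-acetate (2α-OH free; 6α-OTBS)
Conditions: AcCl (1.05 equiv), 2,4,6-collidine, CH2Cl2, −78 °C
Reagents that add atoms: acetyl chloride, CC(=O)Cl
Why: Kinetically controlled acylation: acetyl chloride with the hindered base at low temperature should acetylate the primary C19 hydroxyl in preference to the secondary C2 hydroxyl.

Step 16
Reactants: 25 19-acetate
Product: 26 target, 19-acetoxy-2α,6α-dihydroxy-5β-labda-8,13-dien-15,16-olide
Conditions: aq. HF (48 %), MeCN, 0 °C → rt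
Reagents that add atoms: none
Why: Fluoride-mediated cleavage of the Si–O bond of the TBS ether under mildly acidic conditions that leave the acetate, the butenolide and the C8=C9 double bond intact.

Compound list

1 | (E)-pent-3-en-2-one | C/C=C/C(C)=O | starting material
2 | (E)-2-(triisopropylsilyloxy)penta-1,3-diene | C=C(O[Si](C(C)C)(C(C)C)C(C)C)/C=C/C | intermediate
3 | 2,6-dimethyl-1,4-benzoquinone | CC1=CC(=O)C=C(C)C1=O | starting material
4 | cis-fused cycloadduct: C6,C9-dione, C7=C8, C2=C3 TIPS enol ether, 5β-H, 10β-CH3, 4α-CH3 | [C@@H]1(C)C=C(O[Si](C(C)C)(C(C)C)C(C)C)C[C@]2(C)C(=O)C(C)=CC(=O)[C@H]12 | intermediate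
5 | 6α-hydroxy enone (C9 ketone, C7=C8) | [C@@H]1(C)C=C(O[Si](C(C)C)(C(C)C)C(C)C)C[C@]2(C)C(=O)C(C)=C[C@H](O)[C@H]12 | intermediate
6 | 6α-TBS ether of 5 | [C@@H]1(C)C=C(O[Si](C(C)C)(C(C)C)C(C)C)C[C@]2(C)C(=O)C(C)=C[C@H](O[Si](C)(C)C(C)(C)C)[C@H]12 | intermediate
7 | lithium C8=C9 enolate | [C@@H]1(C)C=C(O[Si](C(C)C)(C(C)C)C(C)C)C[C@]2(C)C(O[Li])=C(C)C[C@H](O[Si](C)(C)C(C)(C)C)[C@H]12 | intermediate (not isolated)
8 | C9 enol triflate (C8=C9), 6α-OTBS, ring A TIPS enol ether | [C@@H]1(C)C=C(O[Si](C(C)C)(C(C)C)C(C)C)C[C@]2(C)C(OS(=O)(=O)C(F)(F)F)=C(C)C[C@H](O[Si](C)(C)C(C)(C)C)[C@H]12 | intermediate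
9 | but-3-ene-1,2-diol (racemic) | C=CC(O)CO | starting material
10 | 1-(methoxymethoxy)but-3-en-2-ol (racemic) | C=CC(O)COCOC | intermediate
11 | B-[4-(methoxymethoxy)-3-(9-BBN-oxy)butyl]-9-BBN | COCOCC(OB1C2CCCC1CCC2)CCB1C2CCCC1CCC2 | intermediate (not isolated)
12 | coupled alcohol: C9–CH2CH2CH(OH)CH2OCH2OCH3 (C13 epimers) | [C@@H]1(C)C=C(O[Si](C(C)C)(C(C)C)C(C)C)C[C@]2(C)C(CCC(O)COCOC)=C(C)C[C@H](O[Si](C)(C)C(C)(C)C)[C@H]12 | intermediate
13 | α-(methoxymethoxy) ketone (C13 carbonyl) | [C@@H]1(C)C=C(O[Si](C(C)C)(C(C)C)C(C)C)C[C@]2(C)C(CCC(=O)COCOC)=C(C)C[C@H](O[Si](C)(C)C(C)(C)C)[C@H]12 | intermediate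
14 | lithium alkoxide adduct of 13 with lithio(trimethylsilyl)diazomethane | [C@@H]1(C)C=C(O[Si](C(C)C)(C(C)C)C(C)C)C[C@]2(C)C(CCC(O[Li])(COCOC)C(=[N+]=[N-])[Si](C)(C)C)=C(C)C[C@H](O[Si](C)(C)C(C)(C)C)[C@H]12 | intermediate (not isolated)
15 | 1-diazoalkene (C13=C14=N2) | [C@@H]1(C)C=C(O[Si](C(C)C)(C(C)C)C(C)C)C[C@]2(C)C(CCC(COCOC)=C=[N+]=[N-])=C(C)C[C@H](O[Si](C)(C)C(C)(C)C)[C@H]12 | intermediate (not isolated)
16 | alkylidene carbene (carbene carbon C14) | [C@@H]1(C)C=C(O[Si](C(C)C)(C(C)C)C(C)C)C[C@]2(C)C(CCC(COCOC)=[C])=C(C)C[C@H](O[Si](C)(C)C(C)(C)C)[C@H]12 | intermediate (not isolated)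
17 | 2-methoxy-2,5-dihydrofuran (ring C; C15 epimers) | [C@@H]1(C)C=C(O[Si](C(C)C)(C(C)C)C(C)C)C[C@]2(C)C(CCC3=CC(OC)OC3)=C(C)C[C@H](O[Si](C)(C)C(C)(C)C)[C@H]12 | intermediate
18 | ring A enone (C2 ketone, C3=C4, 4-CH3) | CC1=CC(=O)C[C@]2(C)C(CCC3=CC(OC)OC3)=C(C)C[C@H](O[Si](C)(C)C(C)(C)C)[C@H]12 | intermediate
19 | C2 trimethylsilyl enol ether with 4β-CH2SiMe2(O-i-Pr), 4α-CH3 | CC(C)O[Si](C)(C)C[C@@]1(C)C=C(O[Si](C)(C)C)C[C@]2(C)C(CCC3=CC(OC)OC3)=C(C)C[C@H](O[Si](C)(C)C(C)(C)C)[C@H]12 | intermediate (not isolated)
20 | C2 ketone with 4β-CH2SiMe2(O-i-Pr), 4α-CH3 | CC(C)O[Si](C)(C)C[C@@]1(C)CC(=O)C[C@]2(C)C(CCC3=CC(OC)OC3)=C(C)C[C@H](O[Si](C)(C)C(C)(C)C)[C@H]12 | intermediate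
21 | butenolide C2 ketone silane | CC(C)O[Si](C)(C)C[C@@]1(C)CC(=O)C[C@]2(C)C(CCC3=CC(=O)OC3)=C(C)C[C@H](O[Si](C)(C)C(C)(C)C)[C@H]12 | intermediate
22 | 19-hydroxy 2-ketone | OC[C@@]1(C)CC(=O)C[C@]2(C)C(CCC3=CC(=O)OC3)=C(C)C[C@H](O[Si](C)(C)C(C)(C)C)[C@H]12 | intermediate
23 | tetramethylammonium diacetoxy(C19-alkoxy)borohydride of 22 | C[N+](C)(C)C.CC(=O)O[BH-](OC(C)=O)OC[C@@]1(C)CC(=O)C[C@]2(C)C(CCC3=CC(=O)OC3)=C(C)C[C@H](O[Si](C)(C)C(C)(C)C)[C@H]12 | intermediate (not isolated)
24 | 2α,19-diol, 6α-OTBS | OC[C@@]1(C)C[C@H](O)C[C@]2(C)C(CCC3=CC(=O)OC3)=C(C)C[C@H](O[Si](C)(C)C(C)(C)C)[C@H]12 | intermediate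
25 | 19-acetate, 2α-OH, 6α-OTBS | CC(=O)OC[C@@]1(C)C[C@H](O)C[C@]2(C)C(CCC3=CC(=O)OC3)=C(C)C[C@H](O[Si](C)(C)C(C)(C)C)[C@H]12 | intermediate
26 | 19-acetoxy-2α,6α-dihydroxy-5β-labda-8,13-dien-15,16-olide | CC(=O)OC[C@@]1(C)C[C@H](O)C[C@]2(C)C(CCC3=CC(=O)OC3)=C(C)C[C@H](O)[C@H]12 | target

Total step count: 16. Longest linear sequence: 15 steps (from 1 to 26 through steps 1–5 and 7–16).

Steps most likely to fail

1. Step 9. The carbene may partition between the acetal C–H bond and cyclopropanation of the C8=C9 double bond, or oligomerise. Fallback: the insertion is moved to a side-chain fragment that has no alkene and no hydrogen at the competing 1,5-position (an ester carbon sits there). Commercial methyl 5-bromo-4-oxopentanoate is solvolysed (HCO2Na, aq. MeOH) to methyl 5-hydroxy-4-oxopentanoate F1 and protected (MOMCl, i-Pr2NEt) as methyl 5-(methoxymethoxy)-4-oxopentanoate F2. The conditions of step 9 should turn this into methyl 3-(5-methoxy-2,5-dihydrofuran-3-yl)propanoate F3, and saponification (LiOH, THF/H2O) gives 3-(5-methoxy-2,5-dihydrofuran-3-yl)propanoic acid F4. Hunsdiecker-type iododecarboxylation (PhI(OAc)2, I2, hν) gives 4-(2-iodoethyl)-2-methoxy-2,5-dihydrofuran F5, and zinc insertion (Zn, LiCl, THF) gives [2-(5-methoxy-2,5-dihydrofuran-3-yl)ethyl]zinc iodide F6. Negishi coupling of F6 with triflate 8 (Pd(OAc)2, SPhos, THF) should then give 17. The fallback sets out from 8 and returns at 17; steps 7 and 8 are then not needed.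

2. Step 12. The ionised acetal may lose methanol and aromatise to the 3-substituted furan instead of being oxidised. Fallback: the same C15–H bond is oxidised by hydride abstraction instead of by ionisation of the methoxy group. 2,3-Dichloro-5,6-dicyano-1,4-benzoquinone in wet CH2Cl2 buffered at pH 7 should remove hydride from the allylic, doubly oxygenated C15, and water should convert the resulting dialkoxycarbenium ion into lactone 21 and methanol; this reaction type is known for benzylidene and allylic acetals. The fallback sets out from 20 and returns at 21 and makes no new isolated compound.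

3. Step 14. Facial selectivity may be poor if hydride is not delivered by the C19 hydroxyl, giving the 2β-epimer.

Further compounds

F1 | step 9 | methyl 5-hydroxy-4-oxopentanoate | COC(=O)CCC(=O)CO
F2 | step 9 | methyl 5-(methoxymethoxy)-4-oxopentanoate | COCOCC(=O)CCC(=O)OC
F3 | step 9 | methyl 3-(5-methoxy-2,5-dihydrofuran-3-yl)propanoate (racemic) | COC(=O)CCC1=CC(OC)OC1
F4 | step 9 | 3-(5-methoxy-2,5-dihydrofuran-3-yl)propanoic acid (racemic) | OC(=O)CCC1=CC(OC)OC1
F5 | step 9 | 4-(2-iodoethyl)-2-methoxy-2,5-dihydrofuran (racemic) | COC1OCC(CCI)=C1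
F6 | step 9 | [2-(5-methoxy-2,5-dihydrofuran-3-yl)ethyl]zinc iodide | COC1OCC(CC[Zn]I)=C1
F0 | step 12 | none | none
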